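**Retrosynthetic overview**
1. The angelate at C7 goes on last; the tiglate at C9 comes from an Evans–Tishchenko reduction that uses tiglic aldehyde as the hydride donor.
2. The bicyclo[3.1.1]heptenone (cyclobutane plus enone) comes from a 1,2-shift of C10 from C1 to C11 in a 2-amino-norbornen-1-ol, which contracts the five-membered ring C1–C11–C5–C4–C10.
3. The norbornene and the seven-membered ring come together from an intramolecular Diels–Alder reaction of a 1-silyloxycyclopentadiene whose C9–C5 tether ends in an E-nitroalkene.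
4. The tether comes from a C8–C9 aldol of 3,3-dimethylpent-4-en-2-one with an α-quaternary β-keto aldehyde, then radical nitration of the vinyl group.
5. The aldehyde comes from enantioselective hydroxymethylation of 3,5-dimethylcyclopentenone (sets C10). Ring order: cyclopentenone (bought), then seven-membered ring and bicyclo[2.2.1] together, then cyclobutane and cyclohexenone by the shift.

Assumption: labels C1–C11 are the longipinane positions of the target (C1 ketone, C2=C3 enone with CH3 on C3, C6 = CMe2, C7 = O-angelate carbon, C8 = CH2, C9 = O-tiglate carbon, C10 = quaternary C–CH3, cyclobutane = C4/C5/C11/C10), and the four starting materials are taken as catalogue compounds.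

**Step 1**
Reactants: 1 3-methylcyclopent-2-en-1-one
Product: 2 (±)-3,5-dimethylcyclopent-2-en-1-one
Conditions: LiN(iPr)2, THF, −78 °C; MeI, −78 → 0 °C
Reagents that add atoms: iodomethane, CI
Why: Kinetic α′-deprotonation gives the cross-conjugated lithium dienolate, which is C-methylated (enolate alkylation); the product is racemic and this centre is erased in step 2.

**Step 2**
Reactants: 2 (±)-3,5-dimethylcyclopent-2-en-1-one
Product: 4 (S)-5-(hydroxymethyl)-3,5-dimethylcyclopent-2-en-1-one, via silyl dienol ether 3 (not isolated)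
Conditions: LiN(iPr)2, THF, −78 °C; Me3SiCl; then Sc(OTf)3 (10 mol %), (R,R)-6,6′-bis(1-hydroxy-2,2-dimethylpropyl)-2,2′-bipyridine (12 mol %), aq. HCHO, DME–H2O, −20 °C
Reagents that add atoms: chlorotrimethylsilane, C[Si](C)(C)Cl (in 3 only); formaldehyde, C=O
Why: Kobayashi-type aqueous Mukaiyama aldol (hydroxymethylation): the chiral scandium–bipyridine complex delivers formaldehyde to one enantiotopic face of the tetrasubstituted enol silane and sets the quaternary centre C10 (S), which later controls every other stereocentre; the ligand antipode is used if the sense of induction is opposite for this enolate.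

**Step 3**
Reactants: 4 (S)-5-(hydroxymethyl)-3,5-dimethylcyclopent-2-en-1-one
Product: 5 (S)-1,4-dimethyl-2-oxocyclopent-3-ene-1-carbaldehyde
Conditions: Dess–Martin periodinane, CH2Cl2, 0 → 23 °C
Reagents that add atoms: none
Why: Dess–Martin oxidation of a neopentyl primary alcohol; the aldehyde has a quaternary α-carbon and cannot enolise or epimerise.

**Step 4**
Reactants: 6 2,2-dimethylbut-3-enoic acid
Product: 7 3,3-dimethylpent-4-en-2-one
Conditions: MeLi (2.1 equiv), Et2O, 0 °C; aqueous work-up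
Reagents that add atoms: methyllithium, [Li]C
Why: Carboxylic acid to methyl ketone: the lithium carboxylate adds MeLi to a stable dilithium gem-diolate that collapses to the ketone only on work-up, so no over-addition.

**Step 5**
Reactants: 5 (S)-1,4-dimethyl-2-oxocyclopent-3-ene-1-carbaldehyde; 7 3,3-dimethylpent-4-en-2-one
Product: 8 (S)-5-[(1R)-1-hydroxy-4,4-dimethyl-3-oxohex-5-en-1-yl]-3,5-dimethylcyclopent-2-en-1-one
Conditions: 7, LiN(iPr)2, THF, −78 °C; then 5 premixed with MgBr2·OEt2, −78 °C; pH 7 buffer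
Reagents that add atoms: none
Why: Crossed aldol in which only the CH3 of 7 can enolise and 5 cannot; under chelation of C9=O and C1=O by magnesium the enolate should add anti to the C10 methyl group (syn to the tied-back ring CH2) to give 9R. The facial bias is small, so a modest ratio is expected and the 9-epimer is removed by chromatography.

**Step 6**
Reactants: 8 (S)-5-[(1R)-1-hydroxy-4,4-dimethyl-3-oxohex-5-en-1-yl]-3,5-dimethylcyclopent-2-en-1-one; 9 (E)-2-methylbut-2-enal
Product: 10 (1R,3R)-1-[(1S)-1,4-dimethyl-2-oxocyclopent-3-en-1-yl]-3-hydroxy-4,4-dimethylhex-5-en-1-yl (E)-2-methylbut-2-enoate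
Conditions: SmI2 (30 mol %), 9 (5 equiv), THF, −10 °C
Reagents that add atoms: none
Why: Evans–Tishchenko reduction: the samarium-bound hemiacetal of the C9 hydroxyl with tiglic aldehyde delivers hydride intramolecularly through a six-membered chair to C7=O, giving the anti-1,3 relationship (7R) and placing the tiglate on C9–O in the same step. The conjugated ring ketone C1=O is also β to this hydroxyl; it is expected to be spared because it is less electrophilic and more hindered.

**Step 7**
Reactants: 10 (1R,3R)-1-[(1S)-1,4-dimethyl-2-oxocyclopent-3-en-1-yl]-3-hydroxy-4,4-dimethylhex-5-en-1-yl (E)-2-methylbut-2-enoate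
Product: 11 (1R,3R,5E)-1-[(1S)-1,4-dimethyl-2-oxocyclopent-3-en-1-yl]-3-hydroxy-4,4-dimethyl-6-nitrohex-5-en-1-yl (E)-2-methylbut-2-enoate
Conditions: AgNO2 (3 equiv), TEMPO (0.4 equiv), 4 Å MS, ClCH2CH2Cl, 70 °C
Reagents that add atoms: silver nitrite, [Ag+].[O-]N=O
Why: Radical nitration of a terminal olefin (NO2 adds to the only unhindered, non-conjugated C=C and TEMPO removes the hydrogen) gives the E-nitroalkene; C6 is quaternary, so no allylic nitro isomer can form.

**Step 8**
Reactants: 11 (1R,3R,5E)-1-[(1S)-1,4-dimethyl-2-oxocyclopent-3-en-1-yl]-3-hydroxy-4,4-dimethyl-6-nitrohex-5-en-1-yl (E)-2-methylbut-2-enoate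
Product: 13 silylated nitro Diels–Alder adduct (1,7-bis(trimethylsilyloxy)-11-endo-nitro-9-tigloyloxy tricycle), via bis-silyl dienol ether 12 (not isolated)
Conditions: Me3SiOTf (2.4 equiv), Et3N (4 equiv), CH2Cl2, −78 → 0 °C; then PhMe, 60 °C, 0.01 M
Reagents that add atoms: trimethylsilyl trifluoromethanesulfonate, C[Si](C)(C)OS(=O)(=O)C(F)(F)F
Why: Soft γ-enolisation (α′ is quaternary) gives a 1-silyloxycyclopentadiene that cannot undergo 1,5-hydrogen shift at C10, and it then reacts in an intramolecular Diels–Alder reaction tethered at the sp3 carbon of the diene. The nucleophilic terminus C4 bonds to the nitroalkene β-carbon C5 and C1 bonds to C11; the tether forces addition on the C9 face, and the E-alkene puts C6 exo and NO2 endo, which sets C1, C4, C5 and C11.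

**Step 9**
Reactants: 13 silylated nitro Diels–Alder adduct (1,7-bis(trimethylsilyloxy)-11-endo-nitro-9-tigloyloxy tricycle)
Product: 16 7-hydroxy-9-tigloyloxylongipin-2-en-1-one, via amino alcohol 14 (not isolated), via diazonium acetate 15 (not isolated)
Conditions: Zn, AcOH–THF–H2O (3:1:1), 0 → 23 °C; filter; NaNO2, 0 → 23 °C
Reagents that add atoms: sodium nitrite, [Na+].[O-]N=O (nitrogen of 15 only); acetic acid, CC(=O)O (acetate of 15 only)
Why: Proposed new method: zinc in aqueous acetic acid reduces the nitro group and removes both silyl groups, and nitrous acid converts the endo amine into an endo diazonium ion whose C11–N bond is antiperiplanar to the C1–C10 bridge bond; pushed by the bridgehead hydroxyl (which can neither ionise nor close to an epoxide), C10 migrates from C1 to C11 with inversion at C11 and loss of N2, contracting the cyclopentane C1/C11/C5/C4/C10 to the cyclobutane C4/C5/C11/C10 and creating the C1 ketone already conjugated with C2=C3; C4, C5 and C10 are untouched and C11 is fixed by the forced backside attack; loss of N2 and formation of C=O should pay for the extra ring strain; the closest known reaction type is the Tiffeneau–Demjanov (semipinacolic) deamination of 2-aminocycloalkanols and the quasi-Favorskii shift of bridged alkoxides, not yet shown for a bicyclo[2.2.1] to bicyclo[3.1.1] change.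

**Step 10**
Reactants: 16 7-hydroxy-9-tigloyloxylongipin-2-en-1-one; 17 (Z)-2-methylbut-2-enoic acid
Product: 19 7-angeloyloxy-9-tigloyloxylongipin-2-en-1-one (CNP0236543.4), via mixed anhydride 18 (not isolated)
Conditions: 17, 2,4,6-Cl3C6H2COCl, Et3N, PhMe, 23 °C; then 16, PhMe, 80 °C
Reagents that add atoms: 2,4,6-trichlorobenzoyl chloride, O=C(Cl)c1c(Cl)cc(Cl)cc1Cl (in 18 only)
Why: Yamaguchi-type mixed-anhydride acylation run without DMAP, which transfers the angeloyl group to the hindered C7 alcohol without Z-to-E isomerisation; no stereocentre is touched.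

**Compound list**
1 | 3-methylcyclopent-2-en-1-one | CC1=CC(=O)CC1 | starting material
2 | (±)-3,5-dimethylcyclopent-2-en-1-one | CC1CC(C)=CC1=O | intermediate
3 | [(2,4-dimethylcyclopenta-1,4-dien-1-yl)oxy]trimethylsilane | CC1=C(O[Si](C)(C)C)C=C(C)C1 | intermediate
4 | (S)-5-(hydroxymethyl)-3,5-dimethylcyclopent-2-en-1-one | OC[C@@]1(C)C(=O)C=C(C)C1 | intermediate
5 | (S)-1,4-dimethyl-2-oxocyclopent-3-ene-1-carbaldehyde | O=C[C@@]1(C)C(=O)C=C(C)C1 | intermediate
6 | 2,2-dimethylbut-3-enoic acid | C=CC(C)(C)C(=O)O | starting material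
7 | 3,3-dimethylpent-4-en-2-one | C=CC(C)(C)C(C)=O | intermediate
8 | (S)-5-[(1R)-1-hydroxy-4,4-dimethyl-3-oxohex-5-en-1-yl]-3,5-dimethylcyclopent-2-en-1-one | C=CC(C)(C)C(=O)C[C@@H](O)[C@@]1(C)C(=O)C=C(C)C1 | intermediate
9 | (E)-2-methylbut-2-enal (tiglic aldehyde) | C/C=C(\C)C=O | starting material
10 | (1R,3R)-1-[(1S)-1,4-dimethyl-2-oxocyclopent-3-en-1-yl]-3-hydroxy-4,4-dimethylhex-5-en-1-yl (E)-2-methylbut-2-enoate | C=CC(C)(C)[C@H](O)C[C@@H](OC(=O)/C(C)=C/C)[C@@]1(C)C(=O)C=C(C)C1 | intermediate
11 | (1R,3R,5E)-1-[(1S)-1,4-dimethyl-2-oxocyclopent-3-en-1-yl]-3-hydroxy-4,4-dimethyl-6-nitrohex-5-en-1-yl (E)-2-methylbut-2-enoate | [O-][N+](=O)/C=C/C(C)(C)[C@H](O)C[C@@H](OC(=O)/C(C)=C/C)[C@@]1(C)C(=O)C=C(C)C1 | intermediate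
12 | (1R,3R,5E)-1-[(1S)-1,4-dimethyl-2-(trimethylsilyloxy)cyclopenta-2,4-dien-1-yl]-4,4-dimethyl-6-nitro-3-(trimethylsilyloxy)hex-5-en-1-yl (E)-2-methylbut-2-enoate | [O-][N+](=O)/C=C/C(C)(C)[C@H](O[Si](C)(C)C)C[C@@H](OC(=O)/C(C)=C/C)[C@@]1(C)C(O[Si](C)(C)C)=CC(C)=C1 | intermediate
13 | Diels–Alder adduct: norbornene C1(OSiMe3, bridgehead)/C2=C3(CH3)/C4/C5/C11 with C10(CH3) as one-carbon bridge (CH3 syn to C2=C3), seven-membered ring C4–C5–C6–C7–C8–C9–C10, C6 exo on C5, 11-endo-NO2, 7-OSiMe3, 9-O-tiglate | C[Si](C)(C)O[C@@H]1C[C@@H](OC(=O)/C(C)=C/C)[C@@]2(C)[C@]3(O[Si](C)(C)C)C=C(C)[C@H]2[C@H](C1(C)C)[C@H]3[N+](=O)[O-] | intermediate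
14 | amino alcohol: as 13 with 1-OH, 7-OH and 11-endo-NH2 | O[C@@H]1C[C@@H](OC(=O)/C(C)=C/C)[C@@]2(C)[C@]3(O)C=C(C)[C@H]2[C@H](C1(C)C)[C@H]3N | intermediate
15 | 11-endo-diazonium acetate of 14 | CC(=O)[O-].O[C@@H]1C[C@@H](OC(=O)/C(C)=C/C)[C@@]2(C)[C@]3(O)C=C(C)[C@H]2[C@H](C1(C)C)[C@H]3[N+]#N | intermediate
16 | 7-hydroxy-9-[(E)-2-methylbut-2-enoyloxy]longipin-2-en-1-one (target without the angelate) | O[C@@H]1C[C@@H](OC(=O)/C(C)=C/C)[C@@]2(C)[C@@H]3C(=O)C=C(C)[C@H]2[C@@H]3C1(C)C | intermediate
17 | (Z)-2-methylbut-2-enoic acid (angelic acid) | C/C=C(/C)C(=O)O | starting material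
18 | (Z)-2-methylbut-2-enoic 2,4,6-trichlorobenzoic anhydride | C/C=C(/C)C(=O)OC(=O)c1c(Cl)cc(Cl)cc1Cl | intermediate
19 | 7-[(Z)-2-methylbut-2-enoyloxy]-9-[(E)-2-methylbut-2-enoyloxy]longipin-2-en-1-one (CNP0236543.4) | C/C=C(/C)C(=O)O[C@@H]1C[C@@H](OC(=O)/C(C)=C/C)[C@@]2(C)[C@@H]3C(=O)C=C(C)[C@H]2[C@@H]3C1(C)C | target

**Step count**
Total steps: 10. Longest linear sequence: 9 (steps 1, 2, 3, 5, 6, 7, 8, 9, 10; step 4 is a one-step side branch).

**Three steps most likely to fail**

Step 9, the new 1,2-shift. The diazonium ion may instead give C2 migration, hydride shift or solvolysis. The fallback sets out from 10 and comes back at 16. It uses known reaction types only, though the closing sulfonate shift, like step 9, has no precedent for this ring change. Dehydrogenative borylation of the vinyl group of 10 (RhCl(CO)(PPh3)2, B2pin2) gives the (E)-alkenylboronate F5. Et3SiOTf and Et3N turn it into the bis-triethylsilyl dienol ether F6 (not isolated), which on heating undergoes the same intramolecular Diels–Alder reaction to the endo-boryl adduct F7. NaBO3·4H2O oxidises the C–B bond with retention to the endo alcohol F8, and MsCl/Et3N gives the endo mesylate F9. Bu4NF then frees the bridgehead alkoxide, which undergoes the anionic shift of a β-sulfonyloxy alkoxide (Tsuchihashi–Suzuki or quasi-Favorskii type) without any free cation; the C7 silyl ether is lost in the same operation, giving 16.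

Step 8, the intramolecular Diels–Alder reaction. It forms a seven-membered ring next to two quaternary carbons, and silyl nitronate formation is a possible side path. The fallback sets out from 12 and comes back at 13, replacing the concerted cycloaddition by a stepwise polar annulation. Catalytic Me3SiOTf at −78 °C triggers a vinylogous Mukaiyama–Michael addition of C4 to C5 and gives the bicyclic silyl nitronate F4, in which the seven-membered ring is already closed. Catalytic Bu4NF then induces the intramolecular silyl-nitronate aldol addition (Seebach–Colvin type) of C11 to the C1 carbonyl with silyl transfer to oxygen, which closes the C1–C11 bond and delivers 13.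

Step 2, the asymmetric hydroxymethylation. Enantioselectivity is untested on this cross-conjugated cyclopentadienyl silyl ether. The fallback sets out from 2 and comes back at 5. The lithium dienolate of 2 is O-acylated with allyl chloroformate to allyl 2,4-dimethylcyclopenta-1,4-dien-1-yl carbonate F1. Decarboxylative asymmetric allylic alkylation (Pd2(dba)3, (S)-t-BuPHOX) gives (R)-5-allyl-3,5-dimethylcyclopent-2-en-1-one F2. PdCl2(MeCN)2 isomerises the allyl group to the (E)-propenyl ketone F3, and OsO4 (cat.)/NaIO4 cleaves the propenyl group to aldehyde 5.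

**Further compounds**
F1 | step 2 | allyl 2,4-dimethylcyclopenta-1,4-dien-1-yl carbonate | CC1=C(OC(=O)OCC=C)C=C(C)C1
F2 | step 2 | (R)-3,5-dimethyl-5-(prop-2-en-1-yl)cyclopent-2-en-1-one | C=CC[C@@]1(C)C(=O)C=C(C)C1
F3 | step 2 | (S)-3,5-dimethyl-5-[(E)-prop-1-en-1-yl]cyclopent-2-en-1-one | C/C=C/[C@@]1(C)C(=O)C=C(C)C1
F4 | step 8 | bicyclic silyl nitronate (cyclopentenone fused at C4–C10 to the seven-membered ring, C5 bearing CH=N(O)OSiMe3, 7-OSiMe3, 9-O-tiglate) | C[Si](C)(C)O[C@@H]1C[C@@H](OC(=O)/C(C)=C/C)[C@@]2(C)C(=O)C=C(C)[C@H]2[C@H](C1(C)C)C=[N+]([O-])O[Si](C)(C)C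
F5 | step 9 | (1R,3R,5E)-1-[(1S)-1,4-dimethyl-2-oxocyclopent-3-en-1-yl]-3-hydroxy-4,4-dimethyl-6-(4,4,5,5-tetramethyl-1,3,2-dioxaborolan-2-yl)hex-5-en-1-yl (E)-2-methylbut-2-enoate | CC1(C)OB(/C=C/C(C)(C)[C@H](O)C[C@@H](OC(=O)/C(C)=C/C)[C@@]2(C)C(=O)C=C(C)C2)OC1(C)C
F6 | step 9 | bis-triethylsilyl dienol ether of F5 | CC1(C)OB(/C=C/C(C)(C)[C@H](O[Si](CC)(CC)CC)C[C@@H](OC(=O)/C(C)=C/C)[C@@]2(C)C(O[Si](CC)(CC)CC)=CC(C)=C2)OC1(C)C
F7 | step 9 | Diels–Alder adduct as 13 with 1-OSiEt3, 7-OSiEt3 and 11-endo-B(pin) | CC[Si](CC)(CC)O[C@@H]1C[C@@H](OC(=O)/C(C)=C/C)[C@@]2(C)[C@]3(O[Si](CC)(CC)CC)C=C(C)[C@H]2[C@H](C1(C)C)[C@H]3B4OC(C)(C)C(C)(C)O4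
F8 | step 9 | 11-endo alcohol from F7 | CC[Si](CC)(CC)O[C@@H]1C[C@@H](OC(=O)/C(C)=C/C)[C@@]2(C)[C@]3(O[Si](CC)(CC)CC)C=C(C)[C@H]2[C@H](C1(C)C)[C@H]3O
F9 | step 9 | 11-endo methanesulfonate of F8 | CC[Si](CC)(CC)O[C@@H]1C[C@@H](OC(=O)/C(C)=C/C)[C@@]2(C)[C@]3(O[Si](CC)(CC)CC)C=C(C)[C@H]2[C@H](C1(C)C)[C@H]3OS(C)(=O)=O
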